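**Plan**

1. Retrosynthesis (pyran locants O1, C2 methyl, C3 CH2OH, C4 side chain, C5 CO2Me, C6 H): remove the three benzyl ethers; cut the enol-ether bond O1–C6 and return O1 to the ester carbon on C5, giving an α-formyl δ-lactone; cut the C5–C6 bond (formyl carbon) and the C4–CH2CO2R bond (one tandem Michael addition/formylation) back to an α,β-unsaturated δ-lactone and an aryl-ethyl acetate; cut the lactone C=C (ring-closing metathesis) and its acrylate ester; cut the C3–vinyl bond to an epoxy alcohol made from crotyl alcohol.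
2. Enabling feature: C5 carries two carbonyl-level carbons, the ring CH (C6) and the CO2Me carbon, and O1 on C2 can bind either one in a six-membered ring. The dihydropyran ring (O1, C2, C3, C4, C5, C6) is therefore a constitutional isomer of an oxan-2-one ring (O1, C2, C3, C4, C5, ester carbon), and acidic methanol moves O1 from the acyl carbon to C6.
3. Forward order: epoxide, anti 1,3-diol, acrylate, oxan-2-one ring by metathesis, side chain plus formyl carbon in one flask, lactone-to-dihydropyran ring switch, hydrogenolysis.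
4. Stereochemistry: C2 (S) from the Sharpless epoxidation; C3 (R) by SN2 inversion in the epoxide opening; C4 (S) by conjugate addition anti to the C3 substituent on the lactone.

Key step: step 9

Remark: the α-formyl lactone 12 is written as its hydroxymethylidene (enol) tautomer with undefined C=C geometry, and 14 as a mixture at its two transient centres; neither affects the outcome.

**Route**

Step 1
Reactants: 1 hydroxytyrosol, 2-(3,4-dihydroxyphenyl)ethanol
Product: 2 2-[3,4-bis(benzyloxy)phenyl]ethanol
Conditions: BnBr (2.2 equiv), K2CO3, acetone, reflux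
Reagents that add atoms: benzyl bromide, BrCc1ccccc1
Why: Williamson ether synthesis in which K2CO3 deprotonates only the two phenols, so the catechol is benzylated and the aliphatic alcohol stays free.

Step 2
Reactants: 2 2-[3,4-bis(benzyloxy)phenyl]ethanol
Product: 3 2-[3,4-bis(benzyloxy)phenyl]ethyl acetate
Conditions: Ac2O, pyridine, DMAP (cat.), CH2Cl2, 0 °C → rt
Reagents that add atoms: acetic anhydride, CC(=O)OC(C)=O
Why: Nucleophile-catalysed O-acylation of the primary alcohol gives the acetate that serves later as the Michael donor.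

Step 3
Reactants: 4 (E)-but-2-en-1-ol (crotyl alcohol)
Product: 5 [(2S,3S)-3-methyloxiran-2-yl]methanol
Conditions: Ti(OiPr)4 (cat.), L-(+)-diisopropyl tartrate (cat.), tBuOOH (anhydrous, in decane), 4 Å molecular sieves, CH2Cl2, −20 °C
Reagents that add atoms: tert-butyl hydroperoxide, CC(C)(C)OO
Why: Sharpless asymmetric epoxidation, in which the titanium tartrate complex with the L-(+)-tartrate delivers oxygen to one face of the E allylic alcohol and sets both epoxide carbons as (2S,3S); the methyl-bearing carbon becomes C2 (S) of the target ring.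

Step 4
Reactants: 5 [(2S,3S)-3-methyloxiran-2-yl]methanol
Product: 6 (2R,3S)-2-ethenylbutane-1,3-diol
Conditions: CH2=CHMgBr (3 equiv), CuI (10 mol %), THF/Et2O, −30 → −15 °C; aq. NH4Cl
Reagents that add atoms: vinylmagnesium bromide, C=C[Mg]Br
Why: Copper-catalysed Grignard opening of a trans-2,3-epoxy alcohol, which should take place at C2 of the magnesium alkoxide with SN2 inversion and so gives the anti 1,3-diol and sets the future C3 (R).

Step 5
Reactants: 6 (2R,3S)-2-ethenylbutane-1,3-diol
Product: 7 (2S,3R)-3-[(benzyloxy)methyl]pent-4-en-2-ol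
Conditions: NaH (1.05 equiv), THF, 0 °C; BnBr (1.0 equiv), Bu4NI (cat.), 0 °C → rt
Reagents that add atoms: benzyl bromide, BrCc1ccccc1
Why: Williamson etherification with limiting base should favour the less hindered primary alkoxide and leave the secondary hydroxyl free for the lactone.

Step 6
Reactants: 7 (2S,3R)-3-[(benzyloxy)methyl]pent-4-en-2-ol
Product: 8 (2S,3R)-3-[(benzyloxy)methyl]pent-4-en-2-yl prop-2-enoate
Conditions: CH2=CHCOCl, Et3N, DMAP (cat.), CH2Cl2, −20 → 0 °C
Reagents that add atoms: acryloyl chloride, C=CC(=O)Cl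
Why: Acylation of the secondary alcohol with an acid chloride, which does not touch the C–O bond of the carbinol carbon.

Step 7
Reactants: 8 (2S,3R)-3-[(benzyloxy)methyl]pent-4-en-2-yl prop-2-enoate
Product: 9 (5R,6S)-5-[(benzyloxy)methyl]-6-methyl-5,6-dihydro-2H-pyran-2-one
Conditions: second-generation Grubbs catalyst (3 mol %), CH2Cl2 (0.01 M), reflux
Reagents that add atoms: none
Why: Ring-closing metathesis of an acrylate with a terminal alkene, a standard entry to 5,6-dihydro-2H-pyran-2-ones, driven by loss of ethene and leaving both stereocenters untouched.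

Step 8
Reactants: 3 2-[3,4-bis(benzyloxy)phenyl]ethyl acetate; 9 (5R,6S)-5-[(benzyloxy)methyl]-6-methyl-5,6-dihydro-2H-pyran-2-one
Product: 12 2-[3,4-bis(benzyloxy)phenyl]ethyl 2-[(4S,5R,6S)-5-[(benzyloxy)methyl]-3-(hydroxymethylidene)-6-methyl-2-oxooxan-4-yl]acetate, via lithium enolate 10 (not isolated), via lithium lactone enolate 11 (not isolated)
Conditions: 3, LiN(iPr)2, THF, −78 °C; then 9, −78 °C; then CF3CH2OCHO, −78 → −20 °C; 1 M HCl to pH 4
Reagents that add atoms: 2,2,2-trifluoroethyl formate, O=COCC(F)(F)F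
Why: Michael addition of a lithium ester enolate to the α,β-unsaturated δ-lactone followed by Claisen-type C-formylation of the lactone enolate formed only at that position; the nucleophile should enter C4 of the lactone anti to the neighbouring benzyloxymethyl group and the cis methyl group, which sets the future C4 (S) trans to C3.

Step 9
Reactants: 12 2-[3,4-bis(benzyloxy)phenyl]ethyl 2-[(4S,5R,6S)-5-[(benzyloxy)methyl]-3-(hydroxymethylidene)-6-methyl-2-oxooxan-4-yl]acetate
Product: 15 methyl (2S,3R,4S)-4-{2-[2-(3,4-bis(benzyloxy)phenyl)ethoxy]-2-oxoethyl}-3-[(benzyloxy)methyl]-2-methyl-3,4-dihydro-2H-pyran-5-carboxylate, via seco hydroxy enol ester 13 (not isolated), via cyclic methyl acetal 14 (not isolated)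
Conditions: HCl (0.1 M, anhydrous), MeOH, 0 °C → rt; then p-TsOH (cat.), PhMe, 60 °C (−MeOH)
Reagents that add atoms: methanol, CO
Why: Acid-catalysed methanolysis of the activated lactone acyl carbon turns it into the methyl ester and frees the secondary hydroxyl (13), which adds to the neighbouring formyl carbon (as aldehyde or its oxocarbenium ion) to give the six-membered acetal 14, and acid-promoted loss of methanol across the acetal carbon and the acidic α-carbon then gives the conjugated enol ether. The closest known reaction type is the Korte acyl-lactone rearrangement of α-formyl lactones into alkyl dihydrofuran- and dihydropyran-carboxylates. The dihydropyran ring closes in the 6-exo-trig mode, by attack of the hydroxyl oxygen on the formyl C=O carbon. No stereocenter is created in the product, because both transient centres of 14 become sp2, and the three existing ones persist since the C–O bond at the methyl-bearing carbon is never broken and neither other centre is enolisable. The step needs the freed hydroxyl to close on the formyl carbon and not on the side-chain ester, needs methanol to open the lactone without exchanging the aryl-ethyl ester, and needs the primary oxygen kept away from the formyl carbon. These are secured by the far higher electrophilicity of the aldehyde with irreversible elimination to the vinylogous carbonate, by the much faster acyl substitution of a δ-lactone bearing an α-acyl group compared with an open-chain ester under dilute acid at room temperature, and by the benzyl ether on the primary oxygen.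

Step 10
Reactants: 15 methyl (2S,3R,4S)-4-{2-[2-(3,4-bis(benzyloxy)phenyl)ethoxy]-2-oxoethyl}-3-[(benzyloxy)methyl]-2-methyl-3,4-dihydro-2H-pyran-5-carboxylate
Product: 16 methyl (2S,3R,4S)-4-{2-[2-(3,4-dihydroxyphenyl)ethoxy]-2-oxoethyl}-3-(hydroxymethyl)-2-methyl-3,4-dihydro-2H-pyran-5-carboxylate (target)
Conditions: H2 (1 atm), 10% Pd/C, EtOAc, rt
Reagents that add atoms: none
Why: Catalytic hydrogenolysis of the two aryl benzyl ethers and the alkyl benzyl ether, in which the electron-poor trisubstituted enol-ether double bond conjugated to the ester should be reduced far more slowly than the benzylic C–O bonds.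

**Compound list**

1 | hydroxytyrosol, 2-(3,4-dihydroxyphenyl)ethanol | OCCc1ccc(O)c(O)c1 | starting material
2 | 2-[3,4-bis(benzyloxy)phenyl]ethanol | OCCc1ccc(OCc2ccccc2)c(OCc2ccccc2)c1 | intermediate
3 | 2-[3,4-bis(benzyloxy)phenyl]ethyl acetate | CC(=O)OCCc1ccc(OCc2ccccc2)c(OCc2ccccc2)c1 | intermediate
4 | (E)-but-2-en-1-ol | C/C=C/CO | starting material
5 | [(2S,3S)-3-methyloxiran-2-yl]methanol | C[C@@H]1O[C@H]1CO | intermediate
6 | (2R,3S)-2-ethenylbutane-1,3-diol | O[C@@H](C)[C@@H](CO)C=C | intermediate
7 | (2S,3R)-3-[(benzyloxy)methyl]pent-4-en-2-ol | O[C@@H](C)[C@@H](COCc1ccccc1)C=C | intermediate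
8 | (2S,3R)-3-[(benzyloxy)methyl]pent-4-en-2-yl prop-2-enoate | C=CC(=O)O[C@@H](C)[C@@H](COCc1ccccc1)C=C | intermediate
9 | (5R,6S)-5-[(benzyloxy)methyl]-6-methyl-5,6-dihydro-2H-pyran-2-one | O=C1C=C[C@H](COCc2ccccc2)[C@H](C)O1 | intermediate
10 | lithium 1-{2-[3,4-bis(benzyloxy)phenyl]ethoxy}ethen-1-olate (lithium enolate of 3) | [Li]OC(=C)OCCc1ccc(OCc2ccccc2)c(OCc2ccccc2)c1 | intermediate
11 | lithium (2S,3R,4S)-4-{2-[2-(3,4-bis(benzyloxy)phenyl)ethoxy]-2-oxoethyl}-3-[(benzyloxy)methyl]-2-methyl-3,4-dihydro-2H-pyran-6-olate (lactone enolate after Michael addition) | [Li]OC1=C[C@@H](CC(=O)OCCc2ccc(OCc3ccccc3)c(OCc3ccccc3)c2)[C@H](COCc2ccccc2)[C@H](C)O1 | intermediate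
12 | 2-[3,4-bis(benzyloxy)phenyl]ethyl 2-[(4S,5R,6S)-5-[(benzyloxy)methyl]-3-(hydroxymethylidene)-6-methyl-2-oxooxan-4-yl]acetate | O=C1O[C@@H](C)[C@@H](COCc2ccccc2)[C@H](CC(=O)OCCc2ccc(OCc3ccccc3)c(OCc3ccccc3)c2)C1=CO | intermediate
13 | 1-{2-[3,4-bis(benzyloxy)phenyl]ethyl} 5-methyl (3S)-3-[(2R,3S)-1-(benzyloxy)-3-hydroxybutan-2-yl]-4-(hydroxymethylidene)pentanedioate (seco hydroxy enol ester) | COC(=O)C(=CO)[C@H]([C@@H]([C@@H](O)C)COCc1ccccc1)CC(=O)OCCc1ccc(OCc2ccccc2)c(OCc2ccccc2)c1 | intermediate
14 | methyl (2S,3R,4S)-4-{2-[2-(3,4-bis(benzyloxy)phenyl)ethoxy]-2-oxoethyl}-3-[(benzyloxy)methyl]-6-methoxy-2-methyloxane-5-carboxylate (mixture at C5 and C6) | COC(=O)C1C(OC)O[C@@H](C)[C@@H](COCc2ccccc2)[C@@H]1CC(=O)OCCc1ccc(OCc2ccccc2)c(OCc2ccccc2)c1 | intermediate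
15 | methyl (2S,3R,4S)-4-{2-[2-(3,4-bis(benzyloxy)phenyl)ethoxy]-2-oxoethyl}-3-[(benzyloxy)methyl]-2-methyl-3,4-dihydro-2H-pyran-5-carboxylate | COC(=O)C1=CO[C@@H](C)[C@@H](COCc2ccccc2)[C@@H]1CC(=O)OCCc1ccc(OCc2ccccc2)c(OCc2ccccc2)c1 | intermediate
16 | methyl (2S,3R,4S)-4-{2-[2-(3,4-dihydroxyphenyl)ethoxy]-2-oxoethyl}-3-(hydroxymethyl)-2-methyl-3,4-dihydro-2H-pyran-5-carboxylate | COC(=O)C1=CO[C@@H](C)[C@@H](CO)[C@@H]1CC(=O)OCCc1ccc(O)c(O)c1 | target

**Summary**

Total step count: 10. Longest linear sequence: 8 steps (4 to 16, steps 3 to 10).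

**Steps most likely to fail**

Step 8. The hard lithium enolate may deprotonate the γ-position of lactone 9 or add to its carbonyl instead of adding in the conjugate sense. Facial selectivity may erode, or proton transfer before formylation may place the formyl group on the side-chain α-carbon. The fallback sets out from 9 and builds the acetic acid arm by oxidation instead. Copper-catalysed conjugate addition of CH2=CHMgBr (CuBr·SMe2, Me3SiCl, THF, −78 °C) should give (4S,5R,6S)-5-[(benzyloxy)methyl]-4-ethenyl-6-methyloxan-2-one F1, in which only one enolisable position remains. Formylation (LiN(iPr)2, then CF3CH2OCHO) should give (4S,5R,6S)-5-[(benzyloxy)methyl]-4-ethenyl-3-(hydroxymethylidene)-6-methyloxan-2-one F2. The Korte rearrangement in acidic methanol should give methyl (2S,3R,4S)-3-[(benzyloxy)methyl]-4-ethenyl-2-methyl-3,4-dihydro-2H-pyran-5-carboxylate F3. Hydroboration and oxidation of the vinyl group (9-BBN, then NaBO3·4H2O) should give methyl (2S,3R,4S)-3-[(benzyloxy)methyl]-4-(2-hydroxyethyl)-2-methyl-3,4-dihydro-2H-pyran-5-carboxylate F4. Oxidation (TEMPO, PhI(OAc)2, MeCN/H2O) should give 2-[(2S,3R,4S)-3-[(benzyloxy)methyl]-5-(methoxycarbonyl)-2-methyl-3,4-dihydro-2H-pyran-4-yl]acetic acid F5. Carbodiimide esterification of F5 with alcohol 2 (EDC·HCl, DMAP, CH2Cl2) comes back to the route at 15.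

Step 9. Methanol may exchange the aryl-ethyl ester, the freed secondary hydroxyl may close on the side-chain ester with loss of alcohol 2, or the sequence may stall at the acetal stage. The fallback sets out from 9 and carries an ester that cannot exchange through the rearrangement. The same tandem Michael addition and formylation with the lithium enolate of tert-butyl acetate should give tert-butyl 2-[(4S,5R,6S)-5-[(benzyloxy)methyl]-3-(hydroxymethylidene)-6-methyl-2-oxooxan-4-yl]acetate F6. The Korte rearrangement should give methyl (2S,3R,4S)-3-[(benzyloxy)methyl]-4-(2-tert-butoxy-2-oxoethyl)-2-methyl-3,4-dihydro-2H-pyran-5-carboxylate F7. Cleavage of the tert-butyl ester (CF3CO2H, CH2Cl2) should give 2-[(2S,3R,4S)-3-[(benzyloxy)methyl]-5-(methoxycarbonyl)-2-methyl-3,4-dihydro-2H-pyran-4-yl]acetic acid F5. Esterification of F5 with alcohol 2 (EDC·HCl, DMAP) comes back to the route at 15.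

Step 10. The enol-ether double bond may be saturated, the aliphatic benzyl ether may be cleaved only slowly, or the freed primary hydroxyl may lactonise onto the side-chain ester during a long reaction. The fallback sets out from 15 and replaces reduction by Lewis-acid dealkylation with a cation scavenger (BCl3, pentamethylbenzene, CH2Cl2, −78 °C), which leaves the alkene alone and comes back to the route at 16. No new compound is made (F0).

Further compounds
F1 | step 8 | (4S,5R,6S)-5-[(benzyloxy)methyl]-4-ethenyl-6-methyloxan-2-one | O=C1O[C@@H](C)[C@@H](COCc2ccccc2)[C@H](C=C)C1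
F2 | step 8 | (4S,5R,6S)-5-[(benzyloxy)methyl]-4-ethenyl-3-(hydroxymethylidene)-6-methyloxan-2-one | O=C1O[C@@H](C)[C@@H](COCc2ccccc2)[C@H](C=C)C1=CO
F3 | step 8 | methyl (2S,3R,4S)-3-[(benzyloxy)methyl]-4-ethenyl-2-methyl-3,4-dihydro-2H-pyran-5-carboxylate | COC(=O)C1=CO[C@@H](C)[C@@H](COCc2ccccc2)[C@@H]1C=C
F4 | step 8 | methyl (2S,3R,4S)-3-[(benzyloxy)methyl]-4-(2-hydroxyethyl)-2-methyl-3,4-dihydro-2H-pyran-5-carboxylate | COC(=O)C1=CO[C@@H](C)[C@@H](COCc2ccccc2)[C@@H]1CCO
F5 | step 8 | 2-[(2S,3R,4S)-3-[(benzyloxy)methyl]-5-(methoxycarbonyl)-2-methyl-3,4-dihydro-2H-pyran-4-yl]acetic acid | COC(=O)C1=CO[C@@H](C)[C@@H](COCc2ccccc2)[C@@H]1CC(=O)O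
F6 | step 9 | tert-butyl 2-[(4S,5R,6S)-5-[(benzyloxy)methyl]-3-(hydroxymethylidene)-6-methyl-2-oxooxan-4-yl]acetate | O=C1O[C@@H](C)[C@@H](COCc2ccccc2)[C@H](CC(=O)OC(C)(C)C)C1=CO
F7 | step 9 | methyl (2S,3R,4S)-3-[(benzyloxy)methyl]-4-(2-tert-butoxy-2-oxoethyl)-2-methyl-3,4-dihydro-2H-pyran-5-carboxylate | COC(=O)C1=CO[C@@H](C)[C@@H](COCc2ccccc2)[C@@H]1CC(=O)OC(C)(C)C
F0 | step 10 | none | none
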